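**Plan**

- With the side chain numbered from the OCH2 carbon (C1') to the isopropylidene carbon (C7'), the retrosynthesis cuts C6'=C7' (cross-metathesis), then the two C–O bonds of the C2'–C3' oxirane (epoxidation of an E-C2'=C3' alkene), then C1'–C2' and C3'–CH3 in one operation, and last C3'–C4' and the vinyl C6'=CH2 bond, which lead back to (R)-epichlorohydrin.
- The enabling feature is the trisubstituted oxirane whose C3' methyl is cis to C1': it maps onto an E alkene that is the sum of a terminal alkyne (C2'≡C3'), a methyl–metal bond and C1' as an aryloxymethyl cation on O7 of the 8-methoxycoumarin (benzopyran-2-one) bicycle, which is bought intact.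
- Forward, the chain is joined in the order C3'–C4' (acetylide opening of the epoxide), C6'=CH2 (sulfonium ylide), then C3'–CH3 and C1'–C2' with the coumarin already on C1', then the oxirane (the only ring formed), then C6'=C7'.
- C5' (R) comes from (R)-epichlorohydrin, whose C–O bond is never broken; the E geometry comes from syn-carboalumination and retentive trapping; C2' (R) and C3' (R) come from reagent-controlled Shi epoxidation with the D-fructose-derived ketone.

Key step: step 7

Assumption: hydrangetin (7-hydroxy-8-methoxycoumarin) is taken as a purchasable coumarin.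

**Route**

Step 1
Reactants: 1 (R)-epichlorohydrin; 2 (trimethylsilyl)acetylene
Product: 4 (2R)-1-chloro-5-(trimethylsilyl)pent-4-yn-2-ol, via lithium (trimethylsilyl)acetylide 3 (not isolated)
Conditions: 2, n-BuLi, THF, −78 °C; BF3·OEt2; then 1, −78 °C; aq. work-up
Reagents that add atoms: none
Why: Yamaguchi–Hirao alkynylation, in which the BF3-activated oxirane is opened by the lithium acetylide in an SN2 reaction at the unsubstituted ring carbon, so the C–Cl bond and the C–O bond of the stereocentre stay intact and the R configuration is carried over.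

Step 2
Reactants: 4 (2R)-1-chloro-5-(trimethylsilyl)pent-4-yn-2-ol
Product: 6 (3R)-6-(trimethylsilyl)hex-1-en-5-yn-3-ol, via epoxide (2R)-2-[3-(trimethylsilyl)prop-2-yn-1-yl]oxirane 5 (not isolated)
Conditions: Me3S+ I− (4 equiv), n-BuLi (3.8 equiv), THF, −20 °C; then 4, −20 °C → rt
Reagents that add atoms: trimethylsulfonium iodide, C[S+](C)C.[I-]
Why: Excess dimethylsulfonium methylide should first close the chlorohydrin to the terminal epoxide, then open it at CH2 and eliminate dimethyl sulfide from the γ-oxido sulfonium salt (the known ylide homologation of terminal epoxides to allylic alcohols), which never breaks the C–O bond of the stereocentre.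

Step 3
Reactants: 6 (3R)-6-(trimethylsilyl)hex-1-en-5-yn-3-ol
Product: 7 (3R)-3-(tert-butyldimethylsilyloxy)-6-(trimethylsilyl)hex-1-en-5-yne
Conditions: TBSCl, imidazole, DMF, rt
Reagents that add atoms: tert-butyldimethylsilyl chloride, CC(C)(C)[Si](C)(C)Cl
Why: Standard imidazole-promoted silylation of a secondary alcohol, giving a silyl ether that tolerates organoaluminium reagents and the later basic epoxidation buffer.

Step 4
Reactants: 7 (3R)-3-(tert-butyldimethylsilyloxy)-6-(trimethylsilyl)hex-1-en-5-yne
Product: 8 (3R)-3-(tert-butyldimethylsilyloxy)hex-1-en-5-yne [(R)-tert-butyl(hex-1-en-5-yn-3-yloxy)dimethylsilane]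
Conditions: K2CO3 (cat.), MeOH, rt
Reagents that add atoms: none
Why: Methanolysis of the alkynyl C–Si bond (protiodesilylation) is fast under catalytic carbonate, whereas the secondary tert-butyldimethylsilyl ether is stable to these conditions.

Step 5
Reactants: 9 hydrangetin (7-hydroxy-8-methoxychromen-2-one)
Product: 10 8-methoxy-7-[(methylsulfanyl)methoxy]chromen-2-one
Conditions: ClCH2SCH3, K2CO3, NaI (cat.), DMF, rt
Reagents that add atoms: chloromethyl methyl sulfide, CSCCl
Why: Williamson O-alkylation of the acidic 7-hydroxycoumarin with an α-chloro sulfide gives the aryl methylthiomethyl ether, which places C1' on O7 at the acetal oxidation level.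

Step 6
Reactants: 10 8-methoxy-7-[(methylsulfanyl)methoxy]chromen-2-one
Product: 11 7-(chloromethoxy)-8-methoxychromen-2-one
Conditions: SO2Cl2 (1.0 equiv), CH2Cl2, −78 → 0 °C; volatiles removed in vacuo, used crude at once
Reagents that add atoms: sulfuryl chloride, ClS(Cl)(=O)=O
Why: Chlorinolysis of an O,S-acetal, in which sulfur is chlorinated and the chlorosulfonium ion fragments to the aryloxymethyl cation–chloride pair, is the standard way from ArOCH2SCH3 to ArOCH2Cl, and the sulfide should react before the arene or the electron-poor C3=C4 bond.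

Step 7
Reactants: 8 (3R)-3-(tert-butyldimethylsilyloxy)hex-1-en-5-yne; 11 7-(chloromethoxy)-8-methoxychromen-2-one; 12 trimethylaluminium
Product: 14 7-{[(2E,5R)-5-(tert-butyldimethylsilyloxy)-3-methylhepta-2,6-dien-1-yl]oxy}-8-methoxychromen-2-one, via alkenylalane [(1E,4R)-4-(tert-butyldimethylsilyloxy)-2-methylhexa-1,5-dien-1-yl]dimethylaluminium 13 (not isolated)
Conditions: 12 (2.2 equiv), Cp2ZrCl2 (0.3 equiv), CH2Cl2, 0 °C → rt; volatiles incl. excess AlMe3 removed in vacuo; CH2Cl2, then 11, −20 °C → rt; aq. Rochelle salt
Reagents that add atoms: none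
Why: A methylzirconocene–aluminium species from Cp2ZrCl2 and AlMe3 should add CH3 and metal syn across the terminal alkyne of 8 with the metal on the terminal carbon C2', giving the (E)-2-methylalkenylalane 13; once free AlMe3 is pumped off, the Lewis-acidic aluminium ionises the C–Cl bond of 11 and the aryloxymethyl oxocarbenium ion is captured at the Al-bearing carbon with retention, so C3'–CH3 and C1'–C2' are both formed in one flask. The closest known reaction type is the Negishi zirconium-catalysed methylalumination of terminal alkynes followed by trapping of the alkenylalane with chloromethyl methyl ether to give E-allylic ethers. No ring is closed. No stereocentre is created and the C5' silyloxy centre is untouched; the E geometry (CH3 cis to C1'), which later defines the trans-oxirane, follows from the syn addition and the retentive substitution. The step needs alkyne-over-alkene and terminal regioselectivity, which the unactivated monosubstituted vinyl group (not carbometalated by Cp2ZrCl2/AlMe3 at room temperature) and the unbranched propargylic CH2 of 8 should secure. It also needs the alkenyl–Al bond to react with the α-chloro ether rather than the lactone carbonyl, which the much higher electrophilicity of 11 at CH2Cl, the low temperature and the prior removal of AlMe3 should secure.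

Step 8
Reactants: 14 7-{[(2E,5R)-5-(tert-butyldimethylsilyloxy)-3-methylhepta-2,6-dien-1-yl]oxy}-8-methoxychromen-2-one
Product: 15 7-({(2R,3R)-3-[(2R)-2-(tert-butyldimethylsilyloxy)but-3-en-1-yl]-3-methyloxiran-2-yl}methoxy)-8-methoxychromen-2-one
Conditions: D-fructose-derived Shi ketone (1,2:4,5-di-O-isopropylidene-β-D-erythro-2,3-hexodiulo-2,6-pyranose, 0.3 equiv), Oxone (2KHSO5·KHSO4·K2SO4), K2CO3, Bu4NHSO4, MeCN–CH2(OMe)2, aq. Na2B4O7/Na2EDTA buffer (pH ≈ 10.5), 0 °C; neutral work-up (pH 7)
Reagents that add atoms: potassium peroxymonosulfate, [K+].[O-]S(=O)(=O)OO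
Why: Shi asymmetric epoxidation, in which the chiral dioxirane formed from the ketone and KHSO5 transfers oxygen through a spiro transition state to one face of the E-trisubstituted C2'=C3' alkene, should give the (2'R,3'R)-oxirane under reagent control with this ketone enantiomer, while the monosubstituted vinyl group and the electron-poor coumarin C3=C4 bond react much more slowly.

Step 9
Reactants: 15 7-({(2R,3R)-3-[(2R)-2-(tert-butyldimethylsilyloxy)but-3-en-1-yl]-3-methyloxiran-2-yl}methoxy)-8-methoxychromen-2-one
Product: 16 7-({(2R,3R)-3-[(2R)-2-hydroxybut-3-en-1-yl]-3-methyloxiran-2-yl}methoxy)-8-methoxychromen-2-one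
Conditions: TBAF, AcOH (1:1), THF, 0 °C → rt
Reagents that add atoms: none
Why: Fluoride-induced desilylation buffered with acetic acid frees the C5' hydroxyl without a basic alkoxide, so the lactone stays closed and the oxirane, whose opening by the C5' oxygen would need a disfavoured 4-exo or 5-endo closure, should survive.

Step 10
Reactants: 16 7-({(2R,3R)-3-[(2R)-2-hydroxybut-3-en-1-yl]-3-methyloxiran-2-yl}methoxy)-8-methoxychromen-2-one; 17 2-methylbut-2-ene
Product: 18 7-({(2R,3R)-3-[(2R)-2-hydroxy-4-methylpent-3-en-1-yl]-3-methyloxiran-2-yl}methoxy)-8-methoxychromen-2-one (target)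
Conditions: 17 (large excess, co-solvent), second-generation Grubbs catalyst (H2IMes)(PCy3)Cl2Ru=CHPh (5 mol %), 1,4-benzoquinone (10 mol %), CH2Cl2, 40 °C, sealed tube
Reagents that add atoms: none
Why: Olefin cross-metathesis with 2-methylbut-2-ene in large excess exchanges the terminal CH2 of the vinyl group for an isopropylidene unit (the established conversion of a terminal alkene into a prenyl-type trisubstituted alkene), while the trisubstituted oxirane, the free allylic hydroxyl and the cyclic electron-poor coumarin C3=C4 bond should not take part and no stereocentre is touched.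

**Compound list**

1 | (R)-epichlorohydrin [(2R)-2-(chloromethyl)oxirane] | ClC[C@H]1CO1 | starting material
2 | (trimethylsilyl)acetylene | C#C[Si](C)(C)C | starting material
3 | lithium (trimethylsilyl)acetylide | [Li]C#C[Si](C)(C)C | intermediate
4 | (2R)-1-chloro-5-(trimethylsilyl)pent-4-yn-2-ol | C[Si](C)(C)C#CC[C@@H](O)CCl | intermediate
5 | (2R)-2-[3-(trimethylsilyl)prop-2-yn-1-yl]oxirane | C[Si](C)(C)C#CC[C@@H]1CO1 | intermediate
6 | (3R)-6-(trimethylsilyl)hex-1-en-5-yn-3-ol | C[Si](C)(C)C#CC[C@@H](O)C=C | intermediate
7 | (3R)-3-(tert-butyldimethylsilyloxy)-6-(trimethylsilyl)hex-1-en-5-yne | C[Si](C)(C)C#CC[C@@H](O[Si](C)(C)C(C)(C)C)C=C | intermediate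
8 | (3R)-3-(tert-butyldimethylsilyloxy)hex-1-en-5-yne | C#CC[C@@H](O[Si](C)(C)C(C)(C)C)C=C | intermediate
9 | hydrangetin (7-hydroxy-8-methoxychromen-2-one) | COc1c(O)ccc2ccc(=O)oc12 | starting material
10 | 8-methoxy-7-[(methylsulfanyl)methoxy]chromen-2-one | COc1c(OCSC)ccc2ccc(=O)oc12 | intermediate
11 | 7-(chloromethoxy)-8-methoxychromen-2-one | COc1c(OCCl)ccc2ccc(=O)oc12 | intermediate
12 | trimethylaluminium | C[Al](C)C | starting material
13 | [(1E,4R)-4-(tert-butyldimethylsilyloxy)-2-methylhexa-1,5-dien-1-yl]dimethylaluminium | C[Al](C)/C=C(\C)C[C@@H](O[Si](C)(C)C(C)(C)C)C=C | intermediate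
14 | 7-{[(2E,5R)-5-(tert-butyldimethylsilyloxy)-3-methylhepta-2,6-dien-1-yl]oxy}-8-methoxychromen-2-one | COc1c(OC/C=C(\C)C[C@@H](O[Si](C)(C)C(C)(C)C)C=C)ccc2ccc(=O)oc12 | intermediate
15 | 7-({(2R,3R)-3-[(2R)-2-(tert-butyldimethylsilyloxy)but-3-en-1-yl]-3-methyloxiran-2-yl}methoxy)-8-methoxychromen-2-one | COc1c(OC[C@H]2O[C@]2(C)C[C@@H](O[Si](C)(C)C(C)(C)C)C=C)ccc2ccc(=O)oc12 | intermediate
16 | 7-({(2R,3R)-3-[(2R)-2-hydroxybut-3-en-1-yl]-3-methyloxiran-2-yl}methoxy)-8-methoxychromen-2-one | COc1c(OC[C@H]2O[C@]2(C)C[C@@H](O)C=C)ccc2ccc(=O)oc12 | intermediate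
17 | 2-methylbut-2-ene | CC=C(C)C | starting material
18 | 7-({(2R,3R)-3-[(2R)-2-hydroxy-4-methylpent-3-en-1-yl]-3-methyloxiran-2-yl}methoxy)-8-methoxychromen-2-one | COc1c(OC[C@H]2O[C@]2(C)C[C@@H](O)C=C(C)C)ccc2ccc(=O)oc12 | target

**Step count**

Total: 10 steps. Longest linear sequence: 8 steps (steps 1–4, then 7–10); steps 5 and 6 form the two-step coumarin branch.

**Steps most likely to fail**

Step 7. The trapping may fail through slow ionisation of the rather electron-poor aryloxymethyl chloride, or through transfer of aluminium-bound groups to the lactone carbonyl instead of to C1'. The fallback sets out from 8 and 12: the same methylalumination gives 13, which is trapped with paraformaldehyde in THF to give (2E,5R)-5-(tert-butyldimethylsilyloxy)-3-methylhepta-2,6-dien-1-ol F1. Mitsunobu etherification of this allylic alcohol with hydrangetin 9 (PPh3, DIAD, THF, 0 °C) then makes the aryl ether by O-alkylation and comes back to the route at 14.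

Step 8. The epoxidation may suffer from insufficient facial selectivity on this allylic aryl ether, from competing oxidation of the vinyl group at high conversion, or from opening of the lactone in the pH 10.5 buffer. The fallback sets out from 8 and passes through (2E,5R)-5-(tert-butyldimethylsilyloxy)-3-methylhepta-2,6-dien-1-ol F1, made as described above. Sharpless asymmetric epoxidation of this primary allylic alcohol (Ti(OiPr)4, D-(−)-diethyl tartrate, t-BuOOH, 4 Å molecular sieves, CH2Cl2, −20 °C) should, by analogy with geraniol-type E-allylic alcohols, give {(2R,3R)-3-[(2R)-2-(tert-butyldimethylsilyloxy)but-3-en-1-yl]-3-methyloxiran-2-yl}methanol F2 and leaves the vinyl group, which is not an allylic alcohol, untouched. Mitsunobu etherification of the epoxy alcohol with 9 (PPh3, DIAD, THF) comes back to the route at 15.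

Step 10. The metathesis may stall at the vinyl group flanked by the carbinol, or ruthenium hydride species may isomerise the allylic alcohol to the ethyl ketone. The fallback sets out from 15: Lemieux–Johnson cleavage of the vinyl group (OsO4 cat., NaIO4, 2,6-lutidine, dioxane–water) should give (2R)-2-(tert-butyldimethylsilyloxy)-3-[(2R,3R)-3-{[(8-methoxy-2-oxochromen-7-yl)oxy]methyl}-2-methyloxiran-2-yl]propanal F3. Wittig olefination with isopropylidenetriphenylphosphorane (from isopropyltriphenylphosphonium iodide and n-BuLi, THF, −78 → 0 °C) should give 7-({(2R,3R)-3-[(2R)-2-(tert-butyldimethylsilyloxy)-4-methylpent-3-en-1-yl]-3-methyloxiran-2-yl}methoxy)-8-methoxychromen-2-one F4. Desilylation with TBAF/AcOH comes back to the route at 18.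

**Further compounds**

F1 | step 7 | (2E,5R)-5-(tert-butyldimethylsilyloxy)-3-methylhepta-2,6-dien-1-ol | OC/C=C(\C)C[C@@H](O[Si](C)(C)C(C)(C)C)C=C
F2 | step 8 | {(2R,3R)-3-[(2R)-2-(tert-butyldimethylsilyloxy)but-3-en-1-yl]-3-methyloxiran-2-yl}methanol | OC[C@H]1O[C@]1(C)C[C@@H](O[Si](C)(C)C(C)(C)C)C=C
F3 | step 10 | (2R)-2-(tert-butyldimethylsilyloxy)-3-[(2R,3R)-3-{[(8-methoxy-2-oxochromen-7-yl)oxy]methyl}-2-methyloxiran-2-yl]propanal | COc1c(OC[C@H]2O[C@]2(C)C[C@@H](O[Si](C)(C)C(C)(C)C)C=O)ccc2ccc(=O)oc12
F4 | step 10 | 7-({(2R,3R)-3-[(2R)-2-(tert-butyldimethylsilyloxy)-4-methylpent-3-en-1-yl]-3-methyloxiran-2-yl}methoxy)-8-methoxychromen-2-one | COc1c(OC[C@H]2O[C@]2(C)C[C@@H](O[Si](C)(C)C(C)(C)C)C=C(C)C)ccc2ccc(=O)oc12
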